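Slowness is what we look for first: the next run should repeat the charge that leaves the most Z2 at the end, and a Z that pairs late spends a shorter stretch as Z2 before that end.

    Z + Z ⇌ Z2 (K1 = 6.45 L mol⁻¹, k1 = 0.0291 L mol⁻¹ s⁻¹)
    Z2 → J (k2 = 0.00829 s⁻¹)

| setting | amber | ochre | green | blue |
|---|---|---|---|---|
| Z | 0.40 M | 0.80 M | 1.5 M | 3.0 M |
| time | 6.0 min | 6.0 min | 6.0 min | 6.0 min |

1. amount of Z2 at the end, in percent of the Z charged for amber, ochre, green, blue, in this order
2. how the row runs (falls all the way / falls, then rises / hardly changes / rises all the way / rises, then falls)

- a species is counted by the Z in it: one Z2 or J counts as two
- a doubled species enters its step squared and goes two at a time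
- "hardly changes" means that all values lie within two and a half points (for a concentration: within two and a half percent of the largest)
- run time (amber): 6.0 min

The first step pairs Z into Z2, and the second drains Z2 into J. Left to the second step, Z2 halves in 1.39 min, shorter than the run of 6.0 min. We set against this a time for the pairing. At the start of amber it is 0.716 min: this is the pairing time, τ = 1/(2kc), the time in which Z at concentration c would halve by the forward pairing, with k its constant. It is shorter than the drain's half-life, so Z2 builds up at first. But τ lengthens as Z falls, so the pairing loses its lead and Z2 then declines.

For our own reckoning, we take the forward pairing by itself, which leaves a third of Z at 2τ, treat the whole charge as becoming Z2 at that moment, and let it drain for the rest of the run. Amber keeps 10.3%. With a starting τ of 0.0955 min, blue keeps 5.56%. Ochre keeps 7.22% and green 6.11%. Our row loses 4.7 percentage points from amber to blue, outside the margin for "hardly changes", and drops at each step, so we expect a row that falls all the way, and we would charge amber.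

The forecast gives 12.5%, 10.5%, 9% and 7.7%, a row that falls all the way, higher than ours at amber, on the ground that "Dilute runs hold more of their Z as free monomer".

The flask gives 10.1%, 8.91%, 7.95% and 7.13%, a row that falls all the way. Amber holds more than the other flasks, and blue also stands above our figure.

The path from Z2 to J is the main reason for the low end amount of Z2 in blue: without it blue ends at 85.2% in place of 7.13%, and the row rises all the way. On the 18.9% of Z left in amber at the end, τ has grown to 3.79 min, longer than the drain's half-life, and the net making of Z2 runs at 0.448 times its net use. On the 5.15% of Z left in blue at the end, τ is 1.85 min, also longer than that half-life.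

(The numbers are invented; the rest is arithmetic.)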